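Cedar carries 3.96 times the pre-initiator of ash, and the pitfall is to read that as shorter chains in cedar, as if a fixed stock of monomer were shared out among the chains begun.

- cedar: free monomer 0.66 M; transfer agent 6.60 mM; protic impurity 0.0330 M; pre-initiator 9.9 mM; time 1.5 h
- ash: free monomer 0.66 M; transfer agent 6.60 mM; protic impurity 0.0330 M; pre-initiator 2.5 mM; time 1.5 h

1. which of the two ends with the longer chains by the average number of monomer units in a chain (chains begun, living or dead) ("neither" if they lie within 10 %) (cedar / ash / neither)
2. average number of monomer units in a chain (chains begun, living or dead) at the end, cedar
3. average number of monomer units in a chain (chains begun, living or dead) at the end, ash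

- the average divides the monomer in chains by the number of chains begun, living and dead together
- run time (cedar): 1.5 h

    free monomer + initiator → living end + monomer in chains (k1 = 0.169 M⁻¹ min⁻¹)
    free monomer + living end → monomer in chains + living end, rate k2*[living end]*[free monomer] (k2 = 2.41 M⁻¹ min⁻¹)
    living end + transfer agent → dead chain (k3 = 5.66 M⁻¹ min⁻¹)
    protic impurity + free monomer → quenched substrate (k4 = 0.628 M⁻¹ min⁻¹)
    pre-initiator → initiator (k5 = 0.134 min⁻¹)

Read column against column, the two recipes differ in pre-initiator and agree in free monomer, transfer agent and protic impurity. The pre-initiator column feeds initiator, and each initiator begins a chain. The transfer-agent column gives the life of a living end: its death on transfer agent is pseudo-first-order, with a mean life at the charge of 26.8 min. The next two columns are taken together. Protic impurity has a half-life in free monomer of 1.67 min, shorter than that life, so propagation starts from about 0.627 M of free monomer, a level that propagation itself then lowers. At that starting level a living end adds a unit every 0.662 min, far quicker than it dies. The quotient is 40.5, the turnover number of a living end at the starting levels: the additions it makes before transfer ends it. No pre-initiator enters this count. With the first unit placed at initiation, my reckoning on the charges gives 41.5 units for cedar and 41.5 for ash, level within the margin of 10 %.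

The forecast says neither, with 38.7 for cedar and 39.8 for ash. It reached these by another road: “I stepped both runs in 10-minute blocks”.

The simulation gives neither, with 38.9 for cedar and 40.0 for ash.

Ash without the loss of living end to transfer agent ends at 89.8 instead of 40.0, so that step is a large part of what holds the chains of ash to their length. Ash recharged with the pre-initiator of cedar ends at 38.9 instead of 40.0, so the difference in pre-initiator is not what sets the length. The neighbour of cedar charged with 0.026 M of transfer agent shortens the life of a living end, and the turnover count, scaled to that charge, gives 11.3 units. The simulation gives 12.5.

The rate constants are those of an exercise; the run is a simulation.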